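**Retrosynthetic overview**
- Flavanone numbering is used (O1, C2, C3, C4, C4a, C5 to C8, C8a; ring A = benzo ring, ring B = trimethoxyphenyl, ring C = pyranone). Ring C is opened at C3–C4 as the reverse of an enantioselective intramolecular alkene hydroacylation. The target is then an isomer of an achiral open aldehyde: a salicylaldehyde whose second ortho oxygen (O1) carries the 1-(ring B)vinyl group.
- Enabling feature: C4 sits on C4a between C8a–O1 and C5–OH, and C2 carries only O1, ring B and C3. The O5–H···O=C4 hydrogen bond therefore points the formyl C–H at O1. C2=C3 is a 1,1-disubstituted enol ether without allylic hydrogen, and its CH2 terminus (C3) is the only place a metal can settle. One closure thus gives ring C, the C4 ketone and the C2 stereocentre.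
- O1–C2 is cut next: Ullmann-type O-vinylation of the less hindered phenol of 2,6-dihydroxy-4-methoxy-3-prenylbenzaldehyde with the 1-bromovinyl arene made from 3,4,5-trimethoxyacetophenone.
- Ring A is bought as 2,4,6-trihydroxybenzaldehyde. The C6 prenyl group comes from C-alkylation and the 7-OMe from methylation of the para hydroxyl.
- Ring order: rings A and B are purchased. Ring C is the only ring formed, and it is closed in the last step.

Key step: step 5

Assumption: the facial sense of the hydroacylation cannot be derived from a closer analogue. The two antipodes of the ligand are equally available, and the sense at C2 is to be established on a first run.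

**Step 1**
Reactants: 1 2,4,6-trihydroxybenzaldehyde; 2 1-bromo-3-methylbut-2-ene (prenyl bromide)
Product: 3 2,4,6-trihydroxy-3-(3-methylbut-2-en-1-yl)benzaldehyde
Conditions: 2 (1.0 equiv), KOH (1.0 equiv), H2O, N2, 0 °C to rt
Reagents that add atoms: none
Why: C-alkylation of an acylphloroglucinol phenolate, in which the protic medium shields the oxygens by hydrogen bonding so that the soft allylic bromide is taken up at ring carbon, and because C3 and C5 of 1 are equivalent only one mono-C-prenyl isomer can form.

**Step 2**
Reactants: 3 2,4,6-trihydroxy-3-(3-methylbut-2-en-1-yl)benzaldehyde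
Product: 4 2,6-dihydroxy-4-methoxy-3-(3-methylbut-2-en-1-yl)benzaldehyde
Conditions: MeI (1.05 equiv), K2CO3 (1.0 equiv), acetone, rt
Reagents that add atoms: iodomethane, CI
Why: Williamson etherification with limiting base, in which the 4-OH (para to the formyl group) is the most acidic hydroxyl and the only one outside the formyl hydrogen-bond network, so it should be methylated first.

**Step 3**
Reactants: 5 1-(3,4,5-trimethoxyphenyl)ethan-1-one
Product: 6 5-(1-bromoethenyl)-1,2,3-trimethoxybenzene
Conditions: P(OPh)3, Br2, CH2Cl2, −60 °C; then Et3N, 5, −60 °C to reflux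
Reagents that add atoms: bromine, BrBr
Why: Ketone-to-vinyl-bromide conversion with the triphenyl phosphite–bromine reagent, in which the carbonyl oxygen is activated on phosphorus, bromide adds and amine-assisted elimination gives the 1-bromoalkene, and the free bromine is consumed before the electron-rich arene enters the flask.

**Step 4**
Reactants: 4 2,6-dihydroxy-4-methoxy-3-(3-methylbut-2-en-1-yl)benzaldehyde; 6 5-(1-bromoethenyl)-1,2,3-trimethoxybenzene
Product: 7 2-hydroxy-4-methoxy-3-(3-methylbut-2-en-1-yl)-6-{[1-(3,4,5-trimethoxyphenyl)ethenyl]oxy}benzaldehyde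
Conditions: CuI (10 mol %), N,N-dimethylglycine (20 mol %), Cs2CO3 (2 equiv), 1,4-dioxane, Ar, 90 °C
Reagents that add atoms: none
Why: Ullmann-type copper-catalysed C(sp2)–O coupling of a phenol with a vinyl bromide, in which the 6-OH has only H5 as ring neighbour while the 2-OH is buried between the formyl and prenyl groups and stays in the chelate, so the less hindered phenoxide should couple.

**Step 5**
Reactants: 7 2-hydroxy-4-methoxy-3-(3-methylbut-2-en-1-yl)-6-{[1-(3,4,5-trimethoxyphenyl)ethenyl]oxy}benzaldehyde
Product: 8 artoflavanone, (2S)-5-hydroxy-7-methoxy-6-(3-methylbut-2-en-1-yl)-2-(3,4,5-trimethoxyphenyl)-2,3-dihydro-4H-chromen-4-one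
Conditions: [Rh(cod)Cl]2 (2.5 mol %), DTBM-SEGPHOS (5 mol %, using the enantiomer that leads to the 2S configuration), Na[B(3,5-(CF3)2C6H3)4] (5 mol %), 2,6-di-tert-butyl-4-methylpyridine (10 mol %), 4 Å MS, 1,4-dioxane, Ar, 80 °C; neutral work-up
Reagents that add atoms: none
Why: Proposed new method: the cationic bisphosphine complex of monovalent rhodium adds oxidatively into the formyl C–H bond of 7, the tethered C2=C3 enol ether binds, the hydride migrates to C2, and the seven-membered acyl alkyl rhodacycle of trivalent rhodium forms the C3–C4 bond by reductive elimination, so that 7 is isomerised to 8 with no atom lost. The closest known reaction type is the enantioselective, endo-selective intramolecular alkene hydroacylation of ortho-(2-substituted allyl)benzaldehydes to 3-substituted tetralones and of N-(1-arylvinyl)- and N-allylindole-2-carbaldehydes with the same catalyst family; what is new is that the benzylic CH2 of those substrates is replaced by the ether oxygen O1, that is, the alkene is an aryl 1-arylvinyl ether. Ring C closes in the endo mode (formally 6-endo-trig, both C2 and C3 become ring members). The only new stereocentre, C2, is fixed when the hydride is delivered to one enantiotopic face of the 1,1-disubstituted alkene, and that face is chosen by the chiral pocket of the bisphosphine, which has to tell ring B from O1. The step needs endo over exo closure, the enol ether over the prenyl alkene, and hydroacylation over decarbonylation: C2 is fully substituted, so rhodium ends on the CH2 terminus and an exo closure would have to build a quaternary centre; C2=C3 has no allylic hydrogen and cannot isomerise away; the trisubstituted prenyl alkene lies beyond the 5-OH and inserts slowly; and the O5–H···O=C4 hydrogen bond keeps the formyl C–H, and hence the metal, on the O1 side next to the alkene, where O1 can act as a hemilabile donor. The hindered pyridine and the sieves keep adventitious acid and water away from the enol ether and the ortho-prenylphenol, and the neutral medium leaves the base-labile C2 centre of the product untouched.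

**Compound list**
1 | 2,4,6-trihydroxybenzaldehyde | O=Cc1c(O)cc(O)cc1O | starting material
2 | 1-bromo-3-methylbut-2-ene (prenyl bromide) | CC(C)=CCBr | starting material
3 | 2,4,6-trihydroxy-3-(3-methylbut-2-en-1-yl)benzaldehyde | O=Cc1c(O)cc(O)c(CC=C(C)C)c1O | intermediate
4 | 2,6-dihydroxy-4-methoxy-3-(3-methylbut-2-en-1-yl)benzaldehyde | O=Cc1c(O)cc(OC)c(CC=C(C)C)c1O | intermediate
5 | 1-(3,4,5-trimethoxyphenyl)ethan-1-one | CC(=O)c1cc(OC)c(OC)c(OC)c1 | starting material
6 | 5-(1-bromoethenyl)-1,2,3-trimethoxybenzene | C=C(Br)c1cc(OC)c(OC)c(OC)c1 | intermediate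
7 | 2-hydroxy-4-methoxy-3-(3-methylbut-2-en-1-yl)-6-{[1-(3,4,5-trimethoxyphenyl)ethenyl]oxy}benzaldehyde | O=Cc1c(OC(=C)c2cc(OC)c(OC)c(OC)c2)cc(OC)c(CC=C(C)C)c1O | intermediate
8 | artoflavanone, (2S)-5-hydroxy-7-methoxy-6-(3-methylbut-2-en-1-yl)-2-(3,4,5-trimethoxyphenyl)-2,3-dihydro-4H-chromen-4-one | COc1cc2c(c(O)c1CC=C(C)C)C(=O)C[C@@H](c1cc(OC)c(OC)c(OC)c1)O2 | target

**Total step count:** 5
**Longest linear sequence:** 4 (steps 1, 2, 4, 5)

**Steps most likely to fail**

**Step 5 (Proposed new method).**
- What may go wrong:
  - decarbonylation of the acyl rhodium hydride before the alkene inserts;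
  - drainage through the exo insertion;
  - β-aryloxide elimination from the alkyl rhodium;
  - acid- or Lewis-acid-induced cleavage or Prins-type closure of the enol ether;
  - weak facial discrimination.
- Fallback (known chemistry, sets out from 4 and comes back at 8):
  - Commercial 2-bromo-1-(3,4,5-trimethoxyphenyl)ethan-1-one F1 is reduced with BH3·SMe2 and the (S)-Me-CBS oxazaborolidine (Corey–Bakshi–Shibata reduction) to (1S)-2-bromo-1-(3,4,5-trimethoxyphenyl)ethan-1-ol F2.
  - A Mitsunobu etherification (PPh3, DIAD, THF, 0 °C) of the less hindered 6-OH of 4 with this alcohol inverts the carbinol centre. It should give 6-[(1R)-2-bromo-1-(3,4,5-trimethoxyphenyl)ethoxy]-2-hydroxy-4-methoxy-3-(3-methylbut-2-en-1-yl)benzaldehyde F3.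
  - An N-heterocyclic-carbene-catalysed intramolecular nucleophilic substitution follows (3-benzyl-5-(2-hydroxyethyl)-4-methylthiazolium chloride, Et3N, 1,4-dioxane, 70 °C). The Breslow intermediate of the formyl group displaces the primary bromide. This closes the same C3–C4 bond without touching C2 and gives 8.

**Step 4.**
- What may go wrong:
  - sluggish turnover, because the chelated, electron-poor phenoxide ties up copper as a salicylaldehyde-type ligand;
  - base-induced dehydrobromination of the vinyl bromide;
  - coupling at the wrong hydroxyl.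
- Fallback (sets out from 4 and comes back at 7):
  - 2-bromo-1-(3,4,5-trimethoxyphenyl)ethan-1-one F1 is reduced with NaBH4 (MeOH, 0 °C) to racemic 2-bromo-1-(3,4,5-trimethoxyphenyl)ethan-1-ol F4.
  - Mitsunobu etherification (PPh3, DIAD, THF) of the 6-OH of 4 gives racemic 6-[2-bromo-1-(3,4,5-trimethoxyphenyl)ethoxy]-2-hydroxy-4-methoxy-3-(3-methylbut-2-en-1-yl)benzaldehyde F5.
  - E2 dehydrobromination (KOtBu, 2.2 equiv, THF, 0 °C) removes the benzylic, oxygen-bearing hydrogen, the only one β to bromine, and gives the enol ether 7.

**Step 1.**
- What may go wrong: O-alkylation, and a second (dearomatising) C-alkylation, competing with mono-C-prenylation.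
- Fallback (sets out from 1 and comes back at 4, replacing steps 1 and 2):
  - 1 is first methylated at the 4-OH (MeI, K2CO3, acetone) to 2,6-dihydroxy-4-methoxybenzaldehyde F6.
  - One of its two equivalent hydroxyls is converted into the tertiary allyl ether with tert-butyl 2-methylbut-3-en-2-yl carbonate and Pd(PPh3)4 (zerovalent palladium, THF, 0 °C). This gives 2-hydroxy-4-methoxy-6-[(2-methylbut-3-en-2-yl)oxy]benzaldehyde F7.
  - An aromatic Claisen rearrangement (N,N-diethylaniline, 130 °C) transfers the five-carbon unit, with allyl inversion, to the only free ortho carbon. This delivers the linear prenyl group and the free phenol of 4.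

**Further compounds**
F1 | step 5 | 2-bromo-1-(3,4,5-trimethoxyphenyl)ethan-1-one | O=C(CBr)c1cc(OC)c(OC)c(OC)c1
F2 | step 5 | (1S)-2-bromo-1-(3,4,5-trimethoxyphenyl)ethan-1-ol | BrC[C@@H](O)c1cc(OC)c(OC)c(OC)c1
F3 | step 5 | 6-[(1R)-2-bromo-1-(3,4,5-trimethoxyphenyl)ethoxy]-2-hydroxy-4-methoxy-3-(3-methylbut-2-en-1-yl)benzaldehyde | O=Cc1c(O[C@@H](CBr)c2cc(OC)c(OC)c(OC)c2)cc(OC)c(CC=C(C)C)c1O
F4 | step 4 | racemic 2-bromo-1-(3,4,5-trimethoxyphenyl)ethan-1-ol | BrCC(O)c1cc(OC)c(OC)c(OC)c1
F5 | step 4 | racemic 6-[2-bromo-1-(3,4,5-trimethoxyphenyl)ethoxy]-2-hydroxy-4-methoxy-3-(3-methylbut-2-en-1-yl)benzaldehyde | O=Cc1c(OC(CBr)c2cc(OC)c(OC)c(OC)c2)cc(OC)c(CC=C(C)C)c1O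
F6 | step 1 | 2,6-dihydroxy-4-methoxybenzaldehyde | O=Cc1c(O)cc(OC)cc1O
F7 | step 1 | 2-hydroxy-4-methoxy-6-[(2-methylbut-3-en-2-yl)oxy]benzaldehyde | O=Cc1c(O)cc(OC)cc1OC(C)(C)C=C
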